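**Assumption:** cathafuran C has no stereocentre and no stereogenic double bond, so it is achiral and is made as such; the trans geometry of the stilbene intermediates is stated but disappears into the furan ring.

## Retrosynthetic overview

1. Both heterocycles are closed in the last step by one oxidant (DDQ) acting on a 2',6'-diprenylated oxyresveratrol, the two dehydrogenative ring closures of the presumed biogenesis.
2. Ring order: the furan ring forms first (2-hydroxystilbene to 2-arylbenzofuran); the pyran ring forms second, from one of two equivalent ortho-prenylphenol units via an ortho-quinone methide and oxa-6π closure. This desymmetrises ring B.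
3. The tetrahydroxystilbene comes from MOM removal after a Suzuki–Miyaura union of a ring B alkenyl boronate with unprotected 4-bromoresorcinol (ring A).
4. The ring B boronate comes from boron–Wittig olefination of a 2,6-diprenyl benzaldehyde, made by twofold Stille prenylation of the 2,6-dibromide of MOM-protected 3,5-dihydroxybenzaldehyde.

## Route

Step 1
Reactants: 1 3,5-dihydroxybenzaldehyde
Product: 2 3,5-bis(methoxymethoxy)benzaldehyde
Conditions: NaH (2.4 equiv), MOMCl (2.4 equiv), DMF, 0 °C → 25 °C
Reagents that add atoms: chloromethyl methyl ether (MOMCl), COCCl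
Why: Williamson-type O-alkylation of both phenoxides gives the bis-MOM ether, which activates the ring for the next step and is later removed by mild acid.

Step 2
Reactants: 2 3,5-bis(methoxymethoxy)benzaldehyde
Product: 3 2,6-dibromo-3,5-bis(methoxymethoxy)benzaldehyde
Conditions: NBS (2.1 equiv), DMF, 0 °C → 25 °C, dark
Reagents that add atoms: N-bromosuccinimide (NBS), O=C1CCC(=O)N1Br
Why: Electrophilic aromatic bromination goes twice to C2 and C6, each para to one alkoxy group and ortho to the other, whereas C4 has no para-alkoxy activation and is flanked by both MOM ethers; this is the usual 2,6-dihalogenation pattern of 3,5-dialkoxyphenyl carbonyl compounds.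

Step 3
Reactants: 3 2,6-dibromo-3,5-bis(methoxymethoxy)benzaldehyde
Product: 4 3,5-bis(methoxymethoxy)-2,6-bis(3-methylbut-2-en-1-yl)benzaldehyde
Conditions: Bu3SnCH2CH=CMe2 (2.6 equiv), Pd(PPh3)4 (10 mol %), DMF, 100 °C
Reagents that add atoms: tributyl(3-methylbut-2-en-1-yl)stannane, CCCC[Sn](CCCC)(CCCC)CC=C(C)C
Why: Twofold Stille coupling; the ortho-formyl group speeds oxidative addition of zerovalent palladium into each C–Br bond, and the allyl group is delivered at its unsubstituted terminus to give the linear prenyl arene, as in the routine Stille allylation of 2-bromobenzaldehydes.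

Step 4
Reactants: 4 3,5-bis(methoxymethoxy)-2,6-bis(3-methylbut-2-en-1-yl)benzaldehyde
Product: 5 2-[(E)-2-[3,5-bis(methoxymethoxy)-2,6-bis(3-methylbut-2-en-1-yl)phenyl]ethenyl]-4,4,5,5-tetramethyl-1,3,2-dioxaborolane
Conditions: CH2(Bpin)2 (1.3 equiv), lithium 2,2,6,6-tetramethylpiperidide (1.3 equiv), THF, 0 °C; then 4, –78 °C → 25 °C
Reagents that add atoms: bis(4,4,5,5-tetramethyl-1,3,2-dioxaborolan-2-yl)methane, CC1(C)OB(CB2OC(C)(C)C(C)(C)O2)OC1(C)C
Why: Boron–Wittig olefination, in which the α-diboryl carbanion adds to the aldehyde and syn boron–oxygen elimination gives the trans alkenyl boronate; geometric purity is not critical because this double bond ends inside the furan ring.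

Step 5
Reactants: 5 2-[(E)-2-[3,5-bis(methoxymethoxy)-2,6-bis(3-methylbut-2-en-1-yl)phenyl]ethenyl]-4,4,5,5-tetramethyl-1,3,2-dioxaborolane; 6 4-bromobenzene-1,3-diol (4-bromoresorcinol)
Product: 7 4-[(E)-2-[3,5-bis(methoxymethoxy)-2,6-bis(3-methylbut-2-en-1-yl)phenyl]ethenyl]benzene-1,3-diol
Conditions: Pd(OAc)2 (5 mol %), SPhos (10 mol %), K3PO4 (3.5 equiv), 1,4-dioxane/H2O 4:1, 80 °C
Reagents that add atoms: none
Why: Suzuki–Miyaura coupling with retention of alkene geometry; the electron-rich biaryl phosphine lets zerovalent palladium insert into the phenoxide-bearing aryl bromide, so ring A needs no protection, and the MOM ethers and prenyl groups are inert to aqueous base.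

Step 6
Reactants: 7 4-[(E)-2-[3,5-bis(methoxymethoxy)-2,6-bis(3-methylbut-2-en-1-yl)phenyl]ethenyl]benzene-1,3-diol
Product: 8 4-[(E)-2-[3,5-dihydroxy-2,6-bis(3-methylbut-2-en-1-yl)phenyl]ethenyl]benzene-1,3-diol
Conditions: HCl (cat., about 0.5 M), MeOH, 25–40 °C, argon
Reagents that add atoms: none
Why: Acid-catalysed acetal exchange with methanol frees both ring B phenols under conditions mild enough to leave ortho-prenylphenols uncyclised, as in MOM removal from prenylated chalcones and stilbenes.

Step 7
Reactants: 8 4-[(E)-2-[3,5-dihydroxy-2,6-bis(3-methylbut-2-en-1-yl)phenyl]ethenyl]benzene-1,3-diol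
Product: 11 cathafuran C, via diprenylbenzofuran triol 9 (not isolated), via ortho-quinone methide 10 (not isolated)
Conditions: DDQ (1.05 equiv), 1,4-dioxane, 25 °C; then DDQ (1.0 equiv), 80 °C
Reagents that add atoms: none
Why: Proposed new method: one oxidant performs both biogenesis-type dehydrogenative cyclisations in one flask, since DDQ first removes two electrons from the 2,4-dihydroxystilbene (the most easily oxidised phenol), the resulting quinone-methide cation is captured at its benzylic carbon by the ortho hydroxyl and tautomerises to benzofuran 9, and the second equivalent abstracts hydride from one benzylic prenyl CH2 to give ortho-quinone methide 10, which closes by oxa-6π electrocyclisation to the 2,2-dimethylchromene; the two prenyl/hydroxyl pairs of 9 are equivalent so either gives 11, the bis-chromene is held back by the DDQ stoichiometry, no stereocentre is formed, and the closest known reactions are the DDQ cyclisation of ortho-prenylphenols to 2,2-dimethylchromenes and the two-electron oxidative cyclisation of 2-hydroxystilbenes to 2-arylbenzofurans with PhI(OAc)2 or iodine.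

## Compound list

1 | 3,5-dihydroxybenzaldehyde | O=Cc1cc(O)cc(O)c1 | starting material
2 | 3,5-bis(methoxymethoxy)benzaldehyde | COCOc1cc(C=O)cc(OCOC)c1 | intermediate
3 | 2,6-dibromo-3,5-bis(methoxymethoxy)benzaldehyde | COCOc1cc(OCOC)c(Br)c(C=O)c1Br | intermediate
4 | 3,5-bis(methoxymethoxy)-2,6-bis(3-methylbut-2-en-1-yl)benzaldehyde | COCOc1cc(OCOC)c(CC=C(C)C)c(C=O)c1CC=C(C)C | intermediate
5 | 2-[(E)-2-[3,5-bis(methoxymethoxy)-2,6-bis(3-methylbut-2-en-1-yl)phenyl]ethenyl]-4,4,5,5-tetramethyl-1,3,2-dioxaborolane | COCOc1cc(OCOC)c(CC=C(C)C)c(/C=C/B2OC(C)(C)C(C)(C)O2)c1CC=C(C)C | intermediate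
6 | 4-bromobenzene-1,3-diol (4-bromoresorcinol) | Oc1ccc(Br)c(O)c1 | starting material
7 | 4-[(E)-2-[3,5-bis(methoxymethoxy)-2,6-bis(3-methylbut-2-en-1-yl)phenyl]ethenyl]benzene-1,3-diol | COCOc1cc(OCOC)c(CC=C(C)C)c(/C=C/c2ccc(O)cc2O)c1CC=C(C)C | intermediate
8 | 4-[(E)-2-[3,5-dihydroxy-2,6-bis(3-methylbut-2-en-1-yl)phenyl]ethenyl]benzene-1,3-diol | CC(C)=CCc1c(O)cc(O)c(CC=C(C)C)c1/C=C/c1ccc(O)cc1O | intermediate
9 | 5-(6-hydroxy-1-benzofuran-2-yl)-4,6-bis(3-methylbut-2-en-1-yl)benzene-1,3-diol, formed in the flask in step 7 | CC(C)=CCc1c(O)cc(O)c(CC=C(C)C)c1-c1cc2ccc(O)cc2o1 | intermediate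
10 | (6Z)-3-hydroxy-5-(6-hydroxy-1-benzofuran-2-yl)-4-(3-methylbut-2-en-1-yl)-6-(3-methylbut-2-en-1-ylidene)cyclohexa-2,4-dien-1-one, formed in the flask in step 7 | CC(C)=C/C=C1\C(=O)C=C(O)C(CC=C(C)C)=C1c1cc2ccc(O)cc2o1 | intermediate
11 | cathafuran C, 5-(6-hydroxy-1-benzofuran-2-yl)-2,2-dimethyl-6-(3-methylbut-2-en-1-yl)-2H-chromen-7-ol | CC(C)=CCc1c(O)cc2c(c1-c1cc3ccc(O)cc3o1)C=CC(C)(C)O2 | target

## Step count and risks

Total steps: 7. Longest linear sequence: 7 steps (1 → 2 → 3 → 4 → 5 → 7 → 8 → 11); 6 is bought and enters in step 5.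

**Step 7 (most likely to fail).** The one-flask twofold DDQ cyclisation may over-oxidise to the bis-chromene, stop at 9, or attack the free resorcinol rings. The fallback sets out from 7, in which ring B is still MOM-protected and cannot form a quinone methide. PhI(OAc)2 (1.05 equiv, MeCN, 0 °C), a trivalent iodine oxidant known to cyclise 2-hydroxystilbenes, closes only the furan ring and gives 2-[3,5-bis(methoxymethoxy)-2,6-bis(3-methylbut-2-en-1-yl)phenyl]-1-benzofuran-6-ol F1. Methanolic HCl as in step 6 then gives the triol 9 as an isolated compound, where the route is rejoined. From 9 only the single chromene closure remains (DDQ, 1.0 equiv, dioxane, 80 °C), giving 11 through 10, with unreacted 9 recovered and recycled.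

**Step 3.** The twofold Stille prenylation has to succeed at two bromides that each carry two ortho substituents, and some branched (reverse-prenyl) product is possible. The fallback sets out from 1 and comes back at 4 without any cross-coupling. Allyl bromide and K2CO3 in acetone give 3,5-bis(prop-2-en-1-yloxy)benzaldehyde F2. A double aromatic Claisen rearrangement (N,N-diethylaniline, 190 °C) is steered to C2 and C6 by the meta-formyl group and by the para relationship to the other oxygen, and gives 3,5-dihydroxy-2,6-di(prop-2-en-1-yl)benzaldehyde F3. NaH and MOMCl give 3,5-bis(methoxymethoxy)-2,6-di(prop-2-en-1-yl)benzaldehyde F4. Cross-metathesis with 2-methylbut-2-ene (second-generation Grubbs catalyst RuCl2(=CHPh)(PCy3)(H2IMes), CH2Cl2, 40 °C) then converts both allyl groups into prenyl groups and gives 4.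

**Step 5.** The Suzuki coupling uses an unprotected, very electron-rich bromoresorcinol, so slow oxidative addition and protodebromination are possible. The fallback sets out from 4 and 6 and comes back at 8 by a Heck reaction on a protected bromide. Wittig methylenation of 4 (Ph3PCH3Br, KOt-Bu, THF) gives 1-ethenyl-3,5-bis(methoxymethoxy)-2,6-bis(3-methylbut-2-en-1-yl)benzene F5. NaH and MOMCl convert 6 into 1-bromo-2,4-bis(methoxymethoxy)benzene F6. Heck coupling of F5 with F6 (Pd(OAc)2, P(t-Bu)3·HBF4, K2CO3, DMF, 110 °C) gives the trans stilbene 1-[(E)-2-[2,4-bis(methoxymethoxy)phenyl]ethenyl]-3,5-bis(methoxymethoxy)-2,6-bis(3-methylbut-2-en-1-yl)benzene F7. Methanolic HCl as in step 6 removes all four MOM groups and gives 8.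

## Further compounds

F1 | step 7 | 2-[3,5-bis(methoxymethoxy)-2,6-bis(3-methylbut-2-en-1-yl)phenyl]-1-benzofuran-6-ol | COCOc1cc(OCOC)c(CC=C(C)C)c(-c2cc3ccc(O)cc3o2)c1CC=C(C)C
F2 | step 3 | 3,5-bis(prop-2-en-1-yloxy)benzaldehyde | C=CCOc1cc(C=O)cc(OCC=C)c1
F3 | step 3 | 3,5-dihydroxy-2,6-di(prop-2-en-1-yl)benzaldehyde | C=CCc1c(O)cc(O)c(CC=C)c1C=O
F4 | step 3 | 3,5-bis(methoxymethoxy)-2,6-di(prop-2-en-1-yl)benzaldehyde | C=CCc1c(OCOC)cc(OCOC)c(CC=C)c1C=O
F5 | step 5 | 1-ethenyl-3,5-bis(methoxymethoxy)-2,6-bis(3-methylbut-2-en-1-yl)benzene | C=Cc1c(CC=C(C)C)c(OCOC)cc(OCOC)c1CC=C(C)C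
F6 | step 5 | 1-bromo-2,4-bis(methoxymethoxy)benzene | COCOc1ccc(Br)c(OCOC)c1
F7 | step 5 | 1-[(E)-2-[2,4-bis(methoxymethoxy)phenyl]ethenyl]-3,5-bis(methoxymethoxy)-2,6-bis(3-methylbut-2-en-1-yl)benzene | COCOc1ccc(/C=C/c2c(CC=C(C)C)c(OCOC)cc(OCOC)c2CC=C(C)C)c(OCOC)c1
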